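Rings C and D are made together. Ring D (the gem-dimethylcyclohexane) is read as a latent cyclohexenone: its gem-dimethyl carbon is a masked ketone, so the quaternary C/D fusion carbon is an aldehyde α-carbon and the fusion CH an enone β-carbon. One amine-catalysed operation on a δ-lactone carrying a 3-formylbutyl chain and an (E)-3-oxobutenyl arm forges the fusion bond (Michael, closing ring C) and the ring-D CH2–CH2 bond next to the quaternary carbon (aldol condensation, closing ring D); the epimeric aldehydes converge through one enamine. The lactone stands in for ring B and is later unravelled; ring A arrives as 3-methylcyclopentenone, ring B closes by metathesis, and a dissolving-metal reduction sets the last two centres.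

Key step: step 7

Remarks on the chemistry:
- Ring letters: A = cyclopentane, B = cyclooctene, C = central cyclohexane, D = gem-dimethylcyclohexane.
- Assumption: the sense of induction in the two catalytic asymmetric steps (1 and 13) is taken from the accepted models for cyclic enones and enoates; should it be opposite, the ligand antipode is used.
- Centres that are erased later (the formyl-bearing carbon in 7 and 8, the carbinol carbons created in steps 13 and 14) are carried as mixtures and left undefined in the SMILES.

Step 1
Reactants: 1 5,6-dihydro-2H-pyran-2-one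
Product: 2 (R)-4-vinyltetrahydro-2H-pyran-2-one
Conditions: potassium vinyltrifluoroborate, [Rh(cod)2]PF6 (3 mol %), (R)-BINAP, toluene/H2O, 105 °C
Reagents that add atoms: potassium vinyltrifluoroborate, C=C[B-](F)(F)F.[K+]
Why: Asymmetric 1,4-addition of the vinylboron reagent to the unsaturated lactone under [Rh(cod)2]PF6/(R)-BINAP catalysis should set the vinyl-bearing centre as R, the ligand selecting the face as in additions to cyclic enones.

Step 2
Reactants: 2 (R)-4-vinyltetrahydro-2H-pyran-2-one
Product: 3 (3S,4S)-3-methyl-4-vinyltetrahydro-2H-pyran-2-one
Conditions: LiN(i-Pr)2, THF, −78 °C; MeI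
Reagents that add atoms: iodomethane, CI
Why: Lithium enolate alkylation, with methyl iodide entering anti to the neighbouring vinyl group; this centre is planarised again in step 3.

Step 3
Reactants: 3 (3S,4S)-3-methyl-4-vinyltetrahydro-2H-pyran-2-one
Product: 4 (3S,4S)-3-methyl-3-(3-methylbut-2-en-1-yl)-4-vinyltetrahydro-2H-pyran-2-one
Conditions: LiN(i-Pr)2, THF/DMPU, −78 °C; prenyl bromide, −78 → −20 °C
Reagents that add atoms: 1-bromo-3-methylbut-2-ene, CC(C)=CCBr
Why: Second enolate alkylation; the allylic bromide attacks the planar enolate anti to the vinyl group, which sets the quaternary carbon with methyl cis to vinyl.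

Step 4
Reactants: 4 (3S,4S)-3-methyl-3-(3-methylbut-2-en-1-yl)-4-vinyltetrahydro-2H-pyran-2-one
Product: 6 (E)-enal lactone, via allylic alcohol 5 (not isolated)
Conditions: SeO2, 1,4-dioxane, 80 °C
Reagents that add atoms: selenium dioxide, O=[Se]=O
Why: Riley allylic oxidation (ene reaction, then [2,3]-shift) at the (E)-methyl of the trisubstituted alkene, the allylic alcohol being oxidised on to the (E)-enal; the monosubstituted vinyl group is much less reactive.

Step 5
Reactants: 6 (E)-enal lactone
Product: 7 aldehyde lactone (both epimers at the formyl-bearing carbon)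
Conditions: Hantzsch ester, dibenzylammonium trifluoroacetate (cat.), THF, 40 °C
Reagents that add atoms: none
Why: Iminium-catalysed transfer hydrogenation reduces only the enal C=C and leaves vinyl and lactone; the new α-centre forms as both epimers, which step 7 funnels into one.

Step 6
Reactants: 7 aldehyde lactone
Product: 8 (E)-enone aldehyde lactone
Conditions: but-3-en-2-one (5 equiv), second-generation Hoveyda–Grubbs catalyst (5 mol %), CH2Cl2, 40 °C
Reagents that add atoms: but-3-en-2-one, CC(=O)C=C
Why: Olefin cross-metathesis of the monosubstituted alkene with the electron-poor partner should give the (E)-enone; aldehyde and lactone are inert.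

Step 7
Reactants: 8 (E)-enone aldehyde lactone
Product: 10 tricyclic enone lactone, via keto aldehyde 9 (not isolated)
Conditions: pyrrolidine (0.3 equiv), PhCO2H (0.3 equiv), toluene (0.02 M), 23 °C then 80 °C
Reagents that add atoms: none
Why: Pyrrolidine condenses with the aldehyde (far more reactive than the enone carbonyl) and both epimers give one trisubstituted enamine, whose α-carbon adds to the enone β-carbon (6-exo-trig enamine Michael addition, ring C); after iminium hydrolysis the methyl ketone of 9 attacks the now non-enolisable aldehyde and water is lost (6-enolexo-exo-trig aldol condensation, ring D). The closest known reaction is the Stork enamine annulation of isobutyraldehyde with methyl vinyl ketone to 4,4-dimethylcyclohexenone, here made intramolecular in its Michael half as in amine-catalysed cyclisations of formyl enones. The trans-fused lactone locks the forming ring C in the chair that has the existing methyl axial; the enone arm must then be equatorial (axial would be 1,3-diaxial to that methyl), which sets the new CH with its hydrogen anti to the neighbouring lactone methine hydrogen. At the new quaternary carbon the bulky enamine terminus should take the equatorial site next to that hydrogen and leave methyl axial, so that formyl and 2-oxopropyl groups are trans-diequatorial and ring D closes trans-fused. Chemoselectivity (aldehyde enamine before ketone), 6-exo over intermolecular Michael addition (dilution) and aldol regiochemistry (the methylene side could only give a four-membered ring) are secured by the substrate; the open question is the axial/equatorial choice at the quaternary carbon.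

Step 8
Reactants: 10 tricyclic enone lactone
Product: 11 tricyclic keto lactone
Conditions: H2 (1 atm), Pd/C, EtOAc, 23 °C
Reagents that add atoms: none
Why: Heterogeneous hydrogenation of the disubstituted enone C=C; no stereocentre is formed.

Step 9
Reactants: 11 tricyclic keto lactone
Product: 12 gem-dimethyl tricyclic lactone
Conditions: Me2Zn, TiCl4, CH2Cl2, −30 → 0 °C
Reagents that add atoms: dimethyltitanium dichloride, C[Ti](C)(Cl)Cl (formed in the flask from Me2Zn, C[Zn]C, and TiCl4)
Why: Geminal dimethylation of a ketone with Me2TiCl2: addition to the unhindered cyclohexanone, ionisation of the tertiary titanium alkoxide and a second methyl transfer, the lactone being inert to this reagent.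

Step 10
Reactants: 12 gem-dimethyl tricyclic lactone
Product: 13 decalin diol
Conditions: LiAlH4, THF, 0 → 23 °C
Reagents that add atoms: none
Why: Hydride reduction of the lactone to the 1,5-diol.

Step 11
Reactants: 13 decalin diol
Product: 14 decalin dialdehyde
Conditions: (COCl)2, DMSO, CH2Cl2, −78 °C; Et3N
Reagents that add atoms: none
Why: Swern oxidation activates both primary alcohols before base is added, so neither lactol nor lactone can form.

Step 12
Reactants: 14 decalin dialdehyde
Product: 15 allyl decalin carbaldehyde
Conditions: Ph3PCH3Br, KN(SiMe3)2, THF; 1.0 equiv ylide added to 14, −78 → 0 °C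
Reagents that add atoms: methylenetriphenylphosphorane, C=P(c1ccccc1)(c1ccccc1)c1ccccc1 (formed in the flask)
Why: Wittig methylenation under kinetic control should take the unhindered aldehyde, because the other aldehyde sits on the quaternary carbon next to an axial methyl.

Step 13
Reactants: 15 allyl decalin carbaldehyde; 16 3-methylcyclopent-2-en-1-one
Product: 19 aldol adduct, via bis(enoxy)silane 17 (not isolated), via lithium enolate 18 (not isolated)
Conditions: 16, CuCl (5 mol %), NaOt-Bu (5 mol %), (S)-p-tol-BINAP (5 mol %), Ph2SiH2, toluene, 0 °C; MeLi, THF, 0 °C; then 15, −78 °C; H2O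
Reagents that add atoms: none
Why: CuH-catalysed asymmetric conjugate reduction sets the ring-A methyl centre as S and gives the regiodefined silyl enol ether, which MeLi turns into the lithium enolate for aldol addition to the non-enolisable aldehyde; the new carbinol centre is a mixture that steps 15 and 17 erase and reset.

Step 14
Reactants: 19 aldol adduct
Product: 20 isopropenyl diol
Conditions: CH2=C(CH3)MgBr (3 equiv), CeCl3, THF, −78 °C; H2O
Reagents that add atoms: isopropenylmagnesium bromide, CC(=C)[Mg]Br
Why: 1,2-Addition of the CeCl3-modified Grignard reagent to the cyclopentanone, CeCl3 suppressing enolisation and retro-aldol cleavage; the carbinol configuration is irrelevant.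

Step 15
Reactants: 20 isopropenyl diol
Product: 22 cross-ring dienone, via β-hydroxy ketone 21 (not isolated)
Conditions: Dess–Martin periodinane, CH2Cl2, 23 °C; then TsOH·H2O (cat.), 40 °C
Reagents that add atoms: none
Why: Dess–Martin oxidation of the secondary alcohol gives a β-hydroxy ketone whose tertiary allylic hydroxyl is lost under acid (aldol-type dehydration) to the fully conjugated dienone, the thermodynamic alkene isomer.

Step 16
Reactants: 22 cross-ring dienone
Product: 23 tetracyclic dienone
Conditions: second-generation Hoveyda–Grubbs catalyst (10 mol %), toluene (1 mM), 80 °C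
Reagents that add atoms: none
Why: Ring-closing metathesis between the allyl group and the isopropenyl terminus of the dienone closes ring B; the cis cyclopentene double bond and the ketone pre-organise the chain, and the eight-membered ring can hold the new trisubstituted alkene only in the cis sense.

Step 17
Reactants: 23 tetracyclic dienone
Product: 26 target alcohol CNP0399382.1, via lithium dienolate 24 (not isolated), via ketone 25 (not isolated)
Conditions: Li, NH3(l)/THF, t-BuOH (1 equiv), −78 °C; then EtOH, −78 → −33 °C; NH4Cl
Reagents that add atoms: none
Why: Birch-type reduction of a linear dienone: two electrons and a proton at the diene terminus give the cross-ring dienolate, ethanol protonates it kinetically at the α-carbon anti to the ring-A methyl (setting the ring-fusion CH and the tetrasubstituted alkene), and the β,γ-unsaturated ketone so released is reduced at once to the thermodynamically preferred carbinol, with hydroxyl on the face away from the angular methyl and the ring-A carbon (the pattern of dienone to homoallylic alcohol reductions in steroids).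

Compound list
1 | 5,6-dihydro-2H-pyran-2-one | O=C1C=CCCO1 | starting material
2 | (R)-4-vinyltetrahydro-2H-pyran-2-one | C=C[C@@H]1CCOC(=O)C1 | intermediate
3 | (3S,4S)-3-methyl-4-vinyltetrahydro-2H-pyran-2-one (methyl trans to vinyl) | C=C[C@@H]1CCOC(=O)[C@H]1C | intermediate
4 | (3S,4S)-3-methyl-3-(3-methylbut-2-en-1-yl)-4-vinyltetrahydro-2H-pyran-2-one (methyl cis to vinyl) | C=C[C@@H]1CCOC(=O)[C@@]1(C)CC=C(C)C | intermediate
5 | allylic alcohol: 4 with the (E)-methyl of the prenyl group hydroxylated | C=C[C@@H]1CCOC(=O)[C@@]1(C)C/C=C(\C)CO | intermediate
6 | (E)-enal lactone: 3-[(E)-3-methyl-4-oxobut-2-en-1-yl] analogue of 4 | C=C[C@@H]1CCOC(=O)[C@@]1(C)C/C=C(\C)C=O | intermediate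
7 | aldehyde lactone: 3-(3-methyl-4-oxobutyl) analogue, both epimers at the formyl-bearing carbon | C=C[C@@H]1CCOC(=O)[C@@]1(C)CCC(C)C=O | intermediate
8 | (E)-enone aldehyde lactone: 7 with vinyl replaced by (E)-3-oxobut-1-en-1-yl | CC(=O)/C=C/[C@@H]1CCOC(=O)[C@@]1(C)CCC(C)C=O | intermediate
9 | keto aldehyde: trans-fused bicyclic lactone, new quaternary carbon with axial methyl and equatorial formyl, 2-oxopropyl equatorial on the neighbouring carbon | O1C(=O)[C@@]2(C)CC[C@](C)(C=O)[C@@H](CC(C)=O)[C@@H]2CC1 | intermediate
10 | tricyclic enone lactone: lactone, ring C and ring D cyclohexenone, both fusions trans | O1C(=O)[C@@]2(C)CC[C@]3(C)C=CC(=O)C[C@H]3[C@@H]2CC1 | intermediate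
11 | tricyclic keto lactone (ring D cyclohexanone) | O1C(=O)[C@@]2(C)CC[C@]3(C)CCC(=O)C[C@H]3[C@@H]2CC1 | intermediate
12 | gem-dimethyl tricyclic lactone | O1C(=O)[C@@]2(C)CC[C@]3(C)CCC(C)(C)C[C@H]3[C@@H]2CC1 | intermediate
13 | decalin diol: trans-decalin with hydroxymethyl on the quaternary carbon and 2-hydroxyethyl on the neighbouring carbon | OC[C@@]1(C)CC[C@]2(C)CCC(C)(C)C[C@H]2[C@@H]1CCO | intermediate
14 | decalin dialdehyde | O=C[C@@]1(C)CC[C@]2(C)CCC(C)(C)C[C@H]2[C@@H]1CC=O | intermediate
15 | allyl decalin carbaldehyde | O=C[C@@]1(C)CC[C@]2(C)CCC(C)(C)C[C@H]2[C@@H]1CC=C | intermediate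
16 | 3-methylcyclopent-2-en-1-one | CC1=CC(=O)CC1 | starting material
17 | bis[(S)-3-methylcyclopent-1-en-1-yloxy]diphenylsilane | C[C@H]1CCC(O[Si](c2ccccc2)(c2ccccc2)OC2=C[C@@H](C)CC2)=C1 | intermediate
18 | lithium (S)-3-methylcyclopent-1-en-1-olate | [Li+].[O-]C1=C[C@@H](C)CC1 | intermediate
19 | aldol adduct: (3S)-3-methylcyclopentanone carrying at its 2-position, trans to methyl, the hydroxymethine linked to the decalin quaternary carbon (carbinol epimers) | O=C1CC[C@H](C)[C@H]1C(O)[C@@]1(C)CC[C@]2(C)CCC(C)(C)C[C@H]2[C@@H]1CC=C | intermediate
20 | isopropenyl diol: 19 with the ketone converted into a tertiary isopropenyl carbinol (carbinol epimers) | C=C(C)C1(O)CC[C@H](C)[C@H]1C(O)[C@@]1(C)CC[C@]2(C)CCC(C)(C)C[C@H]2[C@@H]1CC=C | intermediate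
21 | β-hydroxy ketone: 20 with the secondary alcohol oxidised | C=C(C)C1(O)CC[C@H](C)[C@H]1C(=O)[C@@]1(C)CC[C@]2(C)CCC(C)(C)C[C@H]2[C@@H]1CC=C | intermediate
22 | cross-ring dienone: (S)-2-isopropenyl-5-methylcyclopent-1-enyl ketone of the allyl decalin | C=C(C)C1=C(C(=O)[C@@]2(C)CC[C@]3(C)CCC(C)(C)C[C@H]3[C@@H]2CC=C)[C@@H](C)CC1 | intermediate
23 | tetracyclic dienone: rings A to D closed, ketone at the future carbinol carbon, conjugated with the ring-fusion alkene and the trisubstituted ring-B alkene | O=C1C2=C(CC[C@@H]2C)/C(C)=C\C[C@H]3[C@@H]4CC(C)(C)CC[C@@]4(C)CC[C@]13C | intermediate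
24 | lithium dienolate of 25 | [Li+].C/C1=C2\CC[C@H](C)/C2=C(\[O-])[C@@]2(C)CC[C@]3(C)CCC(C)(C)C[C@H]3[C@@H]2CC1 | intermediate
25 | β,γ-unsaturated ketone: the target with the carbinol oxidised to the ketone | C/C1=C2\CC[C@H](C)[C@@H]2C(=O)[C@@]2(C)CC[C@]3(C)CCC(C)(C)C[C@H]3[C@@H]2CC1 | intermediate
26 | CNP0399382.1, tetracyclic homoallylic alcohol | C/C1=C2\CC[C@H](C)[C@@H]2[C@@H](O)[C@@]2(C)CC[C@]3(C)CCC(C)(C)C[C@H]3[C@@H]2CC1 | target

Total step count: 17. Longest linear sequence: 17 steps (1 → 26); 16 is a purchased partner that enters at step 13.

Steps most likely to fail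

Step 7. What may go wrong is poor facial selectivity at the new quaternary carbon (the enamine terminus taking the axial site, which leads to the cis-fused ring system), or loss of configuration at the γ-carbon of the enone through dienamine formation. The fallback sets out from 7 and separates the two bond formations under Lewis acid control. The aldehyde is converted into its tert-butyldimethylsilyl enol ether F1 (TBSOTf, Et3N). Cross-metathesis with but-3-en-2-one gives the enone silyl enol ether F2. An intramolecular Mukaiyama–Michael addition (TiCl4, CH2Cl2, −78 °C, open transition state) closes ring C to keto aldehyde 9, which is isolated. Aldol condensation with KOH in MeOH comes back to the route at 10.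

Step 16. What may go wrong is slow ring closure onto the conjugated 1,1-disubstituted alkene, so that cross-metathesis of the allyl group leads to oligomers. The fallback sets out from 20 and closes ring B before the dienone exists. Ring-closing metathesis of the diol, whose 1,1-disubstituted alkene is unconjugated and carries an allylic hydroxyl, gives the cyclooctene diol F3. Dess–Martin oxidation to the β-hydroxy ketone F4 and acid dehydration come back to the route at 23.

Step 17. What may go wrong is protonation of the dienolate at the γ-carbon or from the wrong face followed by over-reduction, or reduction of the ketone to the epimeric carbinol. The fallback sets out from 23 and fixes both centres by one syn addition. Reduction with Li/NH3 and one equivalent of t-BuOH is stopped with NH4Cl at ketone 25, which is isolated. KN(SiMe3)2 and PhNTf2 give the dienyl triflate F5, which erases the ring-fusion centre. Reduction with Pd(OAc)2, PPh3, HCO2H and Bu3N gives the ring-B diene F6. Hydroboration–oxidation (BH3·THF; NaOH, H2O2) places boron at the diene terminus and adds H and OH syn from the face opposite the two methyl-bearing neighbours, coming back to the route at 26.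

Further compounds
F1 | step 7 | tert-butyldimethylsilyl enol ether of aldehyde 7 | C=C[C@@H]1CCOC(=O)[C@@]1(C)CCC(C)=CO[Si](C)(C)C(C)(C)C
F2 | step 7 | enone silyl enol ether | CC(=O)/C=C/[C@@H]1CCOC(=O)[C@@]1(C)CCC(C)=CO[Si](C)(C)C(C)(C)C
F3 | step 16 | cyclooctene diol (ring B closed, carbinol epimers) | OC1[C@H]2C(O)(CC[C@@H]2C)/C(C)=C\C[C@H]3[C@@H]4CC(C)(C)CC[C@@]4(C)CC[C@]13C
F4 | step 16 | ring-B β-hydroxy ketone | O=C1[C@H]2C(O)(CC[C@@H]2C)/C(C)=C\C[C@H]3[C@@H]4CC(C)(C)CC[C@@]4(C)CC[C@]13C
F5 | step 17 | dienyl triflate of ketone 25 | C/C1=C2\CC[C@H](C)/C2=C(\OS(=O)(=O)C(F)(F)F)[C@@]2(C)CC[C@]3(C)CCC(C)(C)C[C@H]3[C@@H]2CC1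
F6 | step 17 | ring-B 1,3-diene | C/C1=C2\CC[C@H](C)/C2=C/[C@@]2(C)CC[C@]3(C)CCC(C)(C)C[C@H]3[C@@H]2CC1
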